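## Plan

- **Cuts:** (i) the acyl–O bond of the veratrate; (ii) the oxolane C2–C3 bond, redrawn so that the CH2O branch carbon goes back into the ring, i.e. oxolane ⇐ 2-aryl-3,4-epoxyoxane (6→5 ring contraction); (iii) the aryl–C bond, back to 3,4-di-O-acetyl-D-xylal and an arylboronic acid.
- **Enabling feature:** oxolane C3 carries a one-carbon branch and lies between the two O-bearing ring carbons C2 (ArCH–O) and C4 (CH–OH). Branch carbon and C3 are therefore the two carbons of an oxirane on an oxane whose other ring atoms are already those of the target, and shift of either flanking carbon gives the same oxolane.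
- **Forward order:** aryl onto C1 of D-xylal (all five pentose carbons are kept), protecting-group change, epoxidation, contraction of the oxane to the oxolane (the only ring made, closed last) with reduction of CH=O, esterification, desilylation.
- **Stereochemistry:** C4 is C4 of D-xylose; C2 comes from arylation anti to the leaving C3 acetate (hence cis to C4–O); C3 comes from epoxidation anti to both substituents followed by two inversions in the key step, which gives the all-cis array.

Key step: step 5

Remark: compounds 1, 2 and 10 are taken as commercial; bromide may open oxirane 6 at either carbon and both salts should contract to the same aldehyde 8, so only the salt opened at oxane C4 (7) is listed.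

## Route

Step 1
Reactants: 1 3,4-di-O-acetyl-D-xylal; 2 (3,4-dimethoxyphenyl)boronic acid
Product: 3 (3S,6S)-6-(3,4-dimethoxyphenyl)-3,6-dihydro-2H-pyran-3-yl acetate (aryl and acetoxy cis)
Conditions: Pd(OAc)2 (10 mol %), MeCN, rt
Reagents that add atoms: none
Why: Pd(II)-catalysed Ferrier-type C-arylation of a glycal, in which aryl–Pd adds syn to C1=C2 on the face anti to the allylic C3 acetate and that acetate then leaves by anti β-acetoxy elimination, so the aryl group ends trans to the departed O3 and cis to the C4 acetate.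

Step 2
Reactants: 3 (3S,6S)-6-(3,4-dimethoxyphenyl)-3,6-dihydro-2H-pyran-3-yl acetate
Product: 4 (3S,6S)-6-(3,4-dimethoxyphenyl)-3,6-dihydro-2H-pyran-3-ol
Conditions: K2CO3 (cat.), MeOH, 0 °C to rt
Reagents that add atoms: none
Why: Zemplén-type transesterification removes the acetate, which would be too good a β-leaving group and too prone to migrate in step 5, without touching either stereocenter.

Step 3
Reactants: 4 (3S,6S)-6-(3,4-dimethoxyphenyl)-3,6-dihydro-2H-pyran-3-ol
Product: 5 tert-butyl{[(3S,6S)-6-(3,4-dimethoxyphenyl)-3,6-dihydro-2H-pyran-3-yl]oxy}diphenylsilane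
Conditions: TBDPSCl, imidazole, DMF, rt
Reagents that add atoms: tert-butyl(chloro)diphenylsilane, CC(C)(C)[Si](Cl)(c1ccccc1)c1ccccc1
Why: Standard silylation of a secondary alcohol; the TBDPS ether is bulky (face shielding in step 4), stable to hot bromide and slow to migrate between oxygens.

Step 4
Reactants: 5 tert-butyl{[(3S,6S)-6-(3,4-dimethoxyphenyl)-3,6-dihydro-2H-pyran-3-yl]oxy}diphenylsilane
Product: 6 (1R,2R,5R,6R)-5-[(tert-butyldiphenylsilyl)oxy]-2-(3,4-dimethoxyphenyl)-3,7-dioxabicyclo[4.1.0]heptane (oxirane trans to aryl and to silyloxy)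
Conditions: mCPBA, CH2Cl2, rt
Reagents that add atoms: 3-chloroperoxybenzoic acid, OOC(=O)c1cccc(Cl)c1
Why: Prilezhaev epoxidation without a directing OH, so the peracid should approach the face anti to the two cis allylic substituents (aryl and silyloxy), as is usual for O-protected 2,3-unsaturated pyranosides.

Step 5
Reactants: 6 (1R,2R,5R,6R)-5-[(tert-butyldiphenylsilyl)oxy]-2-(3,4-dimethoxyphenyl)-3,7-dioxabicyclo[4.1.0]heptane
Product: 9 [(2S,3S,4S)-4-[(tert-butyldiphenylsilyl)oxy]-2-(3,4-dimethoxyphenyl)oxolan-3-yl]methanol, via lithium trans-bromohydrinate 7 (not isolated), via all-cis oxolane-3-carbaldehyde 8 (not isolated)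
Conditions: LiBr, tetramethylurea, toluene, 90–110 °C; then 0 °C, NaBH4, EtOH
Reagents that add atoms: none
Why: Lithium-assisted anti (trans-diaxial) attack of bromide on the oxirane gives the lithium trans-bromohydrinate 7, which relaxes to the chair with aryl, O– and Br equatorial, so that the ring bond between the ArCH carbon and the carbinolate carbon lies antiperiplanar to C–Br; push from the alkoxide then moves the ArCH carbon onto the bromide carbon with loss of LiBr (semipinacol 1,2-shift), and the former carbinolate carbon leaves the ring as the formyl group of 8. The closest known reaction type is the lithium bromide promoted Meinwald-type ring contraction of cyclohexene oxides and of 2,3-anhydropyranosides to formylcyclopentanes and C-formyl furanosides. The oxolane is closed by this 1,2-shift of a ring C–C bond (oxane to oxolane contraction, SN2-like with inversion at the migration terminus), not by an exo or endo attack of a chain end. The only new stereocenter, oxolane C3, is set by two successive inversions at the same carbon (bromide opening, then the shift), so the formyl carbon ends on the face opposite to the former oxirane oxygen, cis to the aryl group at C2 (which migrates with retention) and to the silyloxy group at C4 (untouched). The step needs carbon shift in preference to hydride shift, aryl shift or elimination: an equatorial C–Br bond is antiperiplanar only to ring bonds, the nucleophilic and weakly Lewis acidic medium avoids ionisation next to the electron-rich aryl group, and opening at the other oxirane carbon would lead by the mirror shift of C4 to the same aldehyde. Aldehyde 8 is the least stable epimer and a β-silyloxy aldehyde, so it is reduced in the same flask to 9 before epimerisation or β-elimination can set in.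

Step 6
Reactants: 9 [(2S,3S,4S)-4-[(tert-butyldiphenylsilyl)oxy]-2-(3,4-dimethoxyphenyl)oxolan-3-yl]methanol; 10 3,4-dimethoxybenzoyl chloride
Product: 11 [(2S,3S,4S)-4-[(tert-butyldiphenylsilyl)oxy]-2-(3,4-dimethoxyphenyl)oxolan-3-yl]methyl 3,4-dimethoxybenzoate
Conditions: Et3N, DMAP (cat.), CH2Cl2, 0 °C to rt
Reagents that add atoms: none
Why: DMAP-catalysed acylation of the only free hydroxyl group, a primary alcohol, with an aroyl chloride.

Step 7
Reactants: 11 [(2S,3S,4S)-4-[(tert-butyldiphenylsilyl)oxy]-2-(3,4-dimethoxyphenyl)oxolan-3-yl]methyl 3,4-dimethoxybenzoate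
Product: 12 [(2S,3R,4S)-2-(3,4-dimethoxyphenyl)-4-hydroxyoxolan-3-yl]methyl 3,4-dimethoxybenzoate
Conditions: TBAF, AcOH, THF, rt
Reagents that add atoms: none
Why: Fluoride desilylation buffered with acetic acid, which avoids both acid that could ionise the electron-rich benzylic C2–O bond (epimerisation) and free alkoxide that could shift the ester to the cis C4 oxygen.

## Compound list

1 | 3,4-di-O-acetyl-D-xylal, (3R,4R)-3,4-dihydro-2H-pyran-3,4-diyl diacetate | C1=C[C@@H](OC(C)=O)[C@H](OC(C)=O)CO1 | starting material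
2 | (3,4-dimethoxyphenyl)boronic acid | COc1ccc(cc1OC)B(O)O | starting material
3 | (3S,6S)-6-(3,4-dimethoxyphenyl)-3,6-dihydro-2H-pyran-3-yl acetate | COc1ccc(cc1OC)[C@@H]1C=C[C@H](OC(C)=O)CO1 | intermediate
4 | (3S,6S)-6-(3,4-dimethoxyphenyl)-3,6-dihydro-2H-pyran-3-ol | COc1ccc(cc1OC)[C@@H]1C=C[C@H](O)CO1 | intermediate
5 | tert-butyl{[(3S,6S)-6-(3,4-dimethoxyphenyl)-3,6-dihydro-2H-pyran-3-yl]oxy}diphenylsilane | COc1ccc(cc1OC)[C@@H]1C=C[C@H](O[Si](c2ccccc2)(c2ccccc2)C(C)(C)C)CO1 | intermediate
6 | (1R,2R,5R,6R)-5-[(tert-butyldiphenylsilyl)oxy]-2-(3,4-dimethoxyphenyl)-3,7-dioxabicyclo[4.1.0]heptane | COc1ccc(cc1OC)[C@@H]1[C@H]2O[C@H]2[C@H](O[Si](c2ccccc2)(c2ccccc2)C(C)(C)C)CO1 | intermediate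
7 | lithium (2R,3R,4S,5R)-4-bromo-5-[(tert-butyldiphenylsilyl)oxy]-2-(3,4-dimethoxyphenyl)oxan-3-olate | [Li+].COc1ccc(cc1OC)[C@@H]1[C@@H]([O-])[C@H](Br)[C@H](O[Si](c2ccccc2)(c2ccccc2)C(C)(C)C)CO1 | intermediate
8 | (2S,3S,4S)-4-[(tert-butyldiphenylsilyl)oxy]-2-(3,4-dimethoxyphenyl)oxolane-3-carbaldehyde (all-cis) | O=C[C@@H]1[C@H](O[Si](c2ccccc2)(c2ccccc2)C(C)(C)C)CO[C@@H]1c1ccc(OC)c(OC)c1 | intermediate
9 | [(2S,3S,4S)-4-[(tert-butyldiphenylsilyl)oxy]-2-(3,4-dimethoxyphenyl)oxolan-3-yl]methanol | OC[C@@H]1[C@H](O[Si](c2ccccc2)(c2ccccc2)C(C)(C)C)CO[C@@H]1c1ccc(OC)c(OC)c1 | intermediate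
10 | 3,4-dimethoxybenzoyl chloride | COc1ccc(cc1OC)C(Cl)=O | starting material
11 | [(2S,3S,4S)-4-[(tert-butyldiphenylsilyl)oxy]-2-(3,4-dimethoxyphenyl)oxolan-3-yl]methyl 3,4-dimethoxybenzoate | COc1ccc(C(=O)OC[C@@H]2[C@H](O[Si](c3ccccc3)(c3ccccc3)C(C)(C)C)CO[C@@H]2c2ccc(OC)c(OC)c2)cc1OC | intermediate
12 | [(2S,3R,4S)-2-(3,4-dimethoxyphenyl)-4-hydroxyoxolan-3-yl]methyl 3,4-dimethoxybenzoate | COc1ccc(C(=O)OC[C@@H]2[C@H](O)CO[C@@H]2c2ccc(OC)c(OC)c2)cc1OC | target

## Step count and risks

Total step count: 7. Longest linear sequence: 7 steps (1 to 12).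

**Step 5.** The hot medium may epimerise the formyl-bearing carbon or eliminate the β-silyloxy group before the reduction, and opening of the shielded oxirane may be slow. The fallback sets out from 6 and comes back at 9. Opening of 6 with NaN3/NH4Cl (aqueous 2-methoxyethanol, 90 °C) should give the trans-diaxially opened azido alcohol (2R,3S,4S,5S)-4-azido-5-[(tert-butyldiphenylsilyl)oxy]-2-(3,4-dimethoxyphenyl)oxan-3-ol F1. Staudinger reduction (PPh3, THF/H2O) should give the amino alcohol (2R,3S,4S,5S)-4-amino-5-[(tert-butyldiphenylsilyl)oxy]-2-(3,4-dimethoxyphenyl)oxan-3-ol F2. NaNO2 in aqueous AcOH at 0 °C should then expel N2 from the equatorial amine with the same antiperiplanar shift of the ArCH carbon (Tiffeneau–Demjanov-type deaminative contraction, known for trans-2-aminocyclohexanols and 3-amino-3-deoxypyranosides). This gives 8 at a temperature at which it should keep its configuration, and NaBH4 added to the same flask returns to 9.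

**Step 1.** Facial selectivity of the carbopalladation may be poor with the conformationally mobile pentose glycal, and the electron-rich boronic acid may be lost by protodeboronation or homocoupling. The fallback sets out from 10 and comes back at 4. Stille coupling of 10 with tributyl(vinyl)stannane (Pd catalyst) should give 1-(3,4-dimethoxyphenyl)prop-2-en-1-one F3. Corey–Bakshi–Shibata reduction ((R)-Me-CBS, BH3·SMe2) should give (1S)-1-(3,4-dimethoxyphenyl)prop-2-en-1-ol F4. Its sodium alkoxide (NaH, DMF) should open (S)-2-vinyloxirane at the terminal carbon to give (2S)-1-{[(1S)-1-(3,4-dimethoxyphenyl)prop-2-en-1-yl]oxy}but-3-en-2-ol F5. Ring-closing metathesis (Grubbs II, CH2Cl2, 40 °C) then closes the 3,6-dihydro-2H-pyran 4, with the two stereocenters set independently of each other.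

**Step 4.** The alkene is deactivated by two allylic C–O bonds, so epoxidation may be sluggish, with competing oxidation of the dimethoxyarene or incomplete facial selectivity. The fallback sets out from 5 and comes back at 6. Dihydroxylation (OsO4 cat., NMO), which is reliably anti to both allylic substituents in 2,3-unsaturated pyranosides, should give the cis-diol (2R,3S,4R,5R)-5-[(tert-butyldiphenylsilyl)oxy]-2-(3,4-dimethoxyphenyl)oxane-3,4-diol F6. In one flask, MeC(OMe)3/PPTS should give the cyclic methyl orthoacetate of this diol F7, AcBr should open it to the trans-bromo acetate (2R,3R,4S,5R)-4-bromo-5-[(tert-butyldiphenylsilyl)oxy]-2-(3,4-dimethoxyphenyl)oxan-3-yl acetate F8 (inversion at the carbon attacked by bromide), and K2CO3/MeOH should close the oxirane 6 by a second inversion at the same carbon, on the face of the original diol.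

Further compounds
F1 | step 5 | (2R,3S,4S,5S)-4-azido-5-[(tert-butyldiphenylsilyl)oxy]-2-(3,4-dimethoxyphenyl)oxan-3-ol | COc1ccc(cc1OC)[C@@H]1[C@@H](O)[C@H](N=[N+]=[N-])[C@H](O[Si](c2ccccc2)(c2ccccc2)C(C)(C)C)CO1
F2 | step 5 | (2R,3S,4S,5S)-4-amino-5-[(tert-butyldiphenylsilyl)oxy]-2-(3,4-dimethoxyphenyl)oxan-3-ol | COc1ccc(cc1OC)[C@@H]1[C@@H](O)[C@H](N)[C@H](O[Si](c2ccccc2)(c2ccccc2)C(C)(C)C)CO1
F3 | step 1 | 1-(3,4-dimethoxyphenyl)prop-2-en-1-one | COc1ccc(cc1OC)C(=O)C=C
F4 | step 1 | (1S)-1-(3,4-dimethoxyphenyl)prop-2-en-1-ol | COc1ccc(cc1OC)[C@@H](O)C=C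
F5 | step 1 | (2S)-1-{[(1S)-1-(3,4-dimethoxyphenyl)prop-2-en-1-yl]oxy}but-3-en-2-ol | COc1ccc(cc1OC)[C@H](C=C)OC[C@@H](O)C=C
F6 | step 4 | (2R,3S,4R,5R)-5-[(tert-butyldiphenylsilyl)oxy]-2-(3,4-dimethoxyphenyl)oxane-3,4-diol | COc1ccc(cc1OC)[C@@H]1[C@@H](O)[C@@H](O)[C@H](O[Si](c2ccccc2)(c2ccccc2)C(C)(C)C)CO1
F7 | step 4 | cyclic methyl orthoacetate of diol F6 (2-methoxy-2-methyl-1,3-dioxolane fused at oxane C3–C4, orthoester carbon unspecified) | COc1ccc(cc1OC)[C@@H]1[C@H]2OC(C)(OC)O[C@H]2[C@H](O[Si](c3ccccc3)(c3ccccc3)C(C)(C)C)CO1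
F8 | step 4 | (2R,3R,4S,5R)-4-bromo-5-[(tert-butyldiphenylsilyl)oxy]-2-(3,4-dimethoxyphenyl)oxan-3-yl acetate | COc1ccc(cc1OC)[C@@H]1[C@@H](OC(C)=O)[C@H](Br)[C@H](O[Si](c2ccccc2)(c2ccccc2)C(C)(C)C)CO1
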